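If the four flasks below are to come out alike within the margin, the way each is dosed must stop mattering, so write the balance of the reagent and ask whether it pays for every substrate.

| setting | Thursday's | Tuesday's | Saturday's | dawn | midnight | autumn | spring |
|---|---|---|---|---|---|---|---|
| starting material | 0.050 M | 0.050 M | 0.050 M | 0.050 M (fed, over 1.5 h) | 0.050 M | 0.050 M (fed, over 1.5 h) | 0.050 M |
| reagent | 0.10 M | 0.050 M | 0.20 M | 0.100 M | 0.100 M | 0.100 M | 0.100 M |
| second substrate | 0.050 M | 0.050 M | 0.050 M | 0.0500 M | 0.0500 M | 0.0500 M | 0.0500 M |
| third substrate | 0.10 M | 0.10 M | 0.10 M | 0.100 M | 0.100 M (fed, over 1.5 h) | 0.100 M | 0.100 M |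
| temperature | 10 °C | 25 °C | 10 °C |  | 25 °C | 25 °C | 25 °C |
| remark | run made earlier | run made earlier | run made earlier | the addition at −5 °C, then warmed to 25 °C; the feed brings no volume worth counting | all else is in the flask from the start; the feed brings no volume worth counting | all else is in the flask from the start; the feed brings no volume worth counting | everything together at the start |
| time |  |  |  | 4.0 h | 4.0 h | 4.0 h | 4.0 h |

| Thursday's: time / h | Thursday's: target / % | Tuesday's: time / h | Tuesday's: target / % | Saturday's: time / h | Saturday's: target / % |
|---|---|---|---|---|---|
| 1.00 | 38 | 1.33 | 24 | 1.33 | 72 |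
| 3.00 | 50 | 2.50 | 22 | 3.00 | 81 |
| 5.00 | 51 | 4.00 | 20 | 6.00 | 78 |
| 8.00 | 49 | 5.00 | 19 | 10.0 | 73 |

(standard deviation of a reading: 1.5 percentage points)

- the best flask by amount of target, in percent of the starting material charged; "all alike" if 1.5 percentage points covers them all (dawn / midnight / autumn / spring / all alike)
- amount of target at the end, in percent of the starting material charged, dawn
- amount of target at the end, in percent of the starting material charged, midnight
- amount of target at the end, in percent of the starting material charged, autumn
- amount of target at the end, in percent of the starting material charged, spring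

Self-condensation aside, the starting material, second substrate and third substrate each take one reagent per turn. Let C = 50.0%, the cover: reagent charged over the sum of the substrate charges. Paying each substrate charge in full asks for C at one, and these recipes fall short of that by 0.100 M, so the reagent is the limiting reagent.

Read the earlier runs against C. Tuesday's run, at 25.0%, reads at most 24%. Thursday's, at 50.0%, reads at most 51%, and Saturday's, at 100%, at most 81%. The target reading therefore follows C closely at the lower two and stays below it at the third.

The four flasks share their charges, so C does not separate them; they differ in which charge, if any, is fed and, in dawn, in an addition at −5 °C instead of 25 °C. The third substrate is the largest claimant, so hold it back: commit to midnight first and autumn last.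

The forecast names midnight, with dawn 36%, midnight 56%, autumn 14% and spring 40%, arguing that “feeding the third substrate keeps it scarce while reagent is plentiful”.

The flasks give dawn 38.6%, midnight 52.7%, autumn 23.7% and spring 40.0%, so midnight is best, and autumn stands 9.7 percentage points above the forecast.

    2 second substrate → self-condensation product (k = 0.224 M⁻¹ min⁻¹, Ea = 62.0 kJ mol⁻¹)
    second substrate + reagent → second product (k = 0.0904 M⁻¹ min⁻¹, Ea = 55.0 kJ mol⁻¹)
    target ⇌ isomer of the product (K = 0.660, k = 0.00705 min⁻¹, Ea = 95.0 kJ mol⁻¹, ΔH = 14.0 kJ mol⁻¹)
    starting material + reagent → target (k = 0.455 M⁻¹ min⁻¹, Ea = 55.0 kJ mol⁻¹)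
    third substrate + reagent → third product (k = 0.400 M⁻¹ min⁻¹, Ea = 51.0 kJ mol⁻¹)
    (constants at 25 °C)

At C = 50.0%, autumn ends with 0.135% of its reagent left, and target plus isomer of the product come to 37.8% of the starting material charged. Raise autumn's reagent to 0.17 M and C becomes 85.0%. That neighbouring flask keeps 6.60% of its reagent at 4.00 h and 12.4% of its starting material, with the isomer of the product at 31.4% and the target at 56.3%.

The earlier runs and the new flask are calculated for substances that don't exist, noise included.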